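I could not give you the quick number as a ratio of constants, because such a ratio says how the single product starts, and you asked what stands at the end.

    starting material + partner → single product + by-product (k1 = 11 L mol⁻¹ h⁻¹, Ea1 = 82.0 kJ mol⁻¹)
    starting material + partner → other mono adduct + by-product (k2 = 12 L mol⁻¹ h⁻¹, Ea2 = 78.0 kJ mol⁻¹)
    partner + single product → bis adduct + by-product (k3 = 0.22 L mol⁻¹ h⁻¹, Ea3 = 84.0 kJ mol⁻¹)
    partner + other mono adduct → bis adduct + by-product (k4 = 9.4 L mol⁻¹ h⁻¹, Ea4 = 66.0 kJ mol⁻¹)
    gas ⇌ partner, rate k5*(csat - [partner]) (k5 = 0.15 h⁻¹, csat = 1.3 mM)
    single product + by-product → side product (k6 = 0.75 L mol⁻¹ h⁻¹, Ea6 = 89.0 kJ mol⁻¹)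
    single product → over-reaction product (k7 = 2.3 × 10⁻⁵ h⁻¹, Ea7 = 121 kJ mol⁻¹)
    (constants at 60 °C)

in all of them: starting material 0.020 M; gas 1.3 mM (held); time 25 d
- ash: temperature 45 °C
- larch: temperature 90 °C
- elm: temperature 75 °C
- alder: temperature 60 °C

- the flask that comes out highest in share of single product in all that became single product or bis adduct or side product, or "all alike" when all lie within 1.5 percentage points (ash / larch / elm / alder / all alike)
- share of single product in all that became single product or bis adduct or side product, ash
- share of single product in all that became single product or bis adduct or side product, larch
- share of single product in all that became single product or bis adduct or side product, elm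
- share of single product in all that became single product or bis adduct or side product, alder

- at the start none of partner is dissolved
- constants are those at 60 °C; use the activation energies for any other temperature
- the share counts what is present at the end, not what went on to other products

I began with ash. With partner put at its saturation value, starting material falls in a pseudo-first-order way at a = 2.72 L mol⁻¹ h⁻¹ plus 3.18 L mol⁻¹ h⁻¹, times csat, which is 0.00768 h⁻¹. By-product climbs as starting material goes, and I replaced its curve by its mean over the run t: the charge less the charge divided by at, W̄ = 0.0157 M. With the side-product constant at 0.165 L mol⁻¹ h⁻¹, single product then dies at a steady ℓ = 0.00258 h⁻¹. The number I carried is the exposure E = ℓt = 1.55, the lifetimes of single product against by-product that fit into the run.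

The loss to bis adduct, at most 6.85 × 10⁻⁵ h⁻¹, is far slower than ℓ, so I dropped it. The weak point is the start, where supply and use of partner balance at 55.9% of csat, so my a runs high early.

Single product formed and dying at these two steady rates comes to 14.1% of the charge in ash. The products counted in the share cannot exceed the charge, so the ash share lies at or above single product's true part of the charge; I committed to that figure as an estimate of that part, not as a bound on the share.

| Flask | Temperature | E |
|---|---|---|
| ash | 45 °C | 1.55 |
| alder | 60 °C | 8.50 |
| elm | 75 °C | 35.4 |
| larch | 90 °C | 127 |

Ash has the smallest exposure, so I picked ash too.

Your forecast named ash, with 16% there, 0.03% in alder, 0% in elm and 0% in larch. Its ground was that the by-product step runs “far faster than the reaction with the dilute partner”. My estimate of single product's part of the charge lay below its ash share.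

The simulation puts ash highest at 17.3%, with alder at 0.0575%, elm at 0% and larch at 0%, so the forecast stands. The run length would have to change for its ash figure to fail: left for 250 d, ash gives 0%. Alder's exposure of 8.50 is 5.48 times that of ash, and it reckons to 0.0185% of the charge as single product. Alder held 0.0572%, a factor of 3.09, which is a shift of 1.13 in E.

(Its constants stand for no real mixture; the run is a simulation.)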